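**Retrosynthetic overview**
1. Germacrane numbering is used. The ten-membered carbocycle is C1–C10, with C1=C10 carrying C14H3, C4=C5 carrying C15H2OH, and the acyloxy group on C8. The five-membered lactone is O–C6–C7–C11(C13H3)–C12(=O).
2. Enabling feature: C6, the O-bearing carbon of the lactone ring, is allylic to the ring alkene C4=C5 and vicinal to C7. The three lactone substituents (C5 on C6, C8 on C7, C13 on C11) are all trans. The lactone is therefore the 1,2-adduct of a propionic acid C,O-unit on the C6=C7 end of a C4=C5–C6=C7 diene.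
3. Key disconnection: O–C6 and C7–C11 are cut together, by radical–polar carbolactonisation of the monocyclic trienol 17 (one stereocentre, C8) with 2-bromopropanoic acid. Only C8 acylation and desilylation follow.
4. Trienol 17 comes from ring-closing metathesis at C6=C7 of the acyclic tetraenol 16. C8 comes from (R)-2-vinyloxirane, E-C1=C10 from an alkyne carboalumination, and the C4=C5 geometry and C15–O from a butenolide.
5. Ring order: the ten-membered carbocycle is formed first (step 10), the γ-lactone second (step 11).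

Key step: step 11

Assumption: enantiopure (R)-2-vinyloxirane is taken as purchasable. It is also the epoxide recovered from a hydrolytic kinetic resolution of butadiene monoxide.

**Step 1**
Reactants: 1 (R)-2-vinyloxirane; 2 lithium acetylide–ethane-1,2-diamine complex
Product: 3 (3S)-hex-1-en-5-yn-3-ol
Conditions: DMSO, 0 °C to rt; then H2O
Reagents that add atoms: lithium acetylide (as 2), [Li+].[C-]#C
Why: SN2 opening of the epoxide by the acetylide at the unhindered CH2 terminus (epoxide alkynylation) leaves the C–O stereocentre untouched, so the (R)-epoxide should deliver the (S)-carbinol that becomes C8.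

**Step 2**
Reactants: 3 (3S)-hex-1-en-5-yn-3-ol
Product: 4 triethyl{[(3S)-hex-1-en-5-yn-3-yl]oxy}silane
Conditions: Et3SiCl, imidazole, CH2Cl2, 0 °C
Reagents that add atoms: chlorotriethylsilane, CC[Si](Cl)(CC)CC
Why: Standard silyl ether formation masks the C8 hydroxyl against the organometallic steps with a group that can later be removed beside a primary tert-butyldimethylsilyl ether.

**Step 3**
Reactants: 4 triethyl{[(3S)-hex-1-en-5-yn-3-yl]oxy}silane; 5 oxirane
Product: 8 (3E,6S)-4-methyl-6-(triethylsilyloxy)octa-3,7-dien-1-ol, via alkenyldimethylalane 6 (not isolated), via lithium alkenylalanate 7 (not isolated)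
Conditions: Me3Al, Cp2ZrCl2 (0.25 equiv), CH2Cl2, 0 °C to rt; volatiles removed; n-BuLi, hexane/THF, −78 to 0 °C; 5, 0 °C to rt; aqueous Rochelle salt
Reagents that add atoms: trimethylaluminium, C[Al](C)C; oxirane (5), C1CO1
Why: The Negishi carboalumination adds CH3 and Al syn across the terminal alkyne (much faster than across the hindered vinyl group) and so fixes the E geometry of C1=C10, and the derived alanate opens oxirane with retention at the alkenyl carbon to add C2 and C3.

**Step 4**
Reactants: 8 (3E,6S)-4-methyl-6-(triethylsilyloxy)octa-3,7-dien-1-ol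
Product: 9 (3S,5E)-8-iodo-5-methyl-3-(triethylsilyloxy)octa-1,5-diene
Conditions: I2, PPh3, imidazole, CH2Cl2, 0 °C
Reagents that add atoms: iodine, II
Why: Appel-type iodination of the only free, primary alcohol proceeds under buffered conditions that spare the silyl ether and both alkenes.

**Step 5**
Reactants: 9 (3S,5E)-8-iodo-5-methyl-3-(triethylsilyloxy)octa-1,5-diene; 10 4-bromofuran-2(5H)-one
Product: 12 4-[(3E,6S)-4-methyl-6-(triethylsilyloxy)octa-3,7-dien-1-yl]furan-2(5H)-one, via alkylzinc iodide 11 (not isolated)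
Conditions: Zn dust, LiCl, THF, 40 °C; then 10, Pd(OAc)2 (2 mol %), SPhos (4 mol %), THF, rt
Reagents that add atoms: 4-bromofuran-2(5H)-one (10), O=C1C=C(Br)CO1
Why: LiCl-promoted zinc insertion gives a non-basic alkylzinc iodide for a Negishi sp3–sp2 coupling at the vinylogous acyl bromide, and the butenolide ring locks C15 and C6 cis on C4=C5, which is the ring-trans geometry of the target.

**Step 6**
Reactants: 12 4-[(3E,6S)-4-methyl-6-(triethylsilyloxy)octa-3,7-dien-1-yl]furan-2(5H)-one
Product: 13 4-[(3E,6S)-4-methyl-6-(triethylsilyloxy)octa-3,7-dien-1-yl]-2,5-dihydrofuran-2-ol (anomeric mixture)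
Conditions: i-Bu2AlH (1.1 equiv), CH2Cl2, −78 °C; aqueous Rochelle salt; used crude
Reagents that add atoms: none
Why: Partial lactone reduction stops at the aluminium hemiacetal at low temperature, and the neutral work-up should avoid dehydration to the furan.

**Step 7**
Reactants: 13 4-[(3E,6S)-4-methyl-6-(triethylsilyloxy)octa-3,7-dien-1-yl]-2,5-dihydrofuran-2-ol
Product: 14 (2Z)-2-[(3E,6S)-4-methyl-6-(triethylsilyloxy)octa-3,7-dien-1-yl]penta-2,4-dien-1-ol
Conditions: Ph3PCH3Br, KN(SiMe3)2, THF, 0 °C; then 13, −78 °C to rt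
Reagents that add atoms: methyltriphenylphosphonium bromide, C[P+](c1ccccc1)(c1ccccc1)c1ccccc1.[Br-]
Why: Wittig methylenation of the ring-opened (Z)-4-hydroxy enal tautomer of the lactol gives the terminal diene and frees C15–OH, with the C4=C5 geometry inherited from the former ring.

**Step 8**
Reactants: 14 (2Z)-2-[(3E,6S)-4-methyl-6-(triethylsilyloxy)octa-3,7-dien-1-yl]penta-2,4-dien-1-ol
Product: 15 (3S,5E,9Z)-9-[(tert-butyldimethylsilyloxy)methyl]-5-methyl-3-(triethylsilyloxy)dodeca-1,5,9,11-tetraene
Conditions: TBSCl, imidazole, CH2Cl2, 0 °C to rt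
Reagents that add atoms: tert-butylchlorodimethylsilane, CC(C)(C)[Si](C)(C)Cl
Why: Silylation of the primary allylic alcohol keeps C15–OH from acting as a nucleophile towards C6 in step 11 and from competing in the acylation of step 14.

**Step 9**
Reactants: 15 (3S,5E,9Z)-9-[(tert-butyldimethylsilyloxy)methyl]-5-methyl-3-(triethylsilyloxy)dodeca-1,5,9,11-tetraene
Product: 16 (3S,5E,9Z)-9-[(tert-butyldimethylsilyloxy)methyl]-5-methyldodeca-1,5,9,11-tetraen-3-ol
Conditions: PPTS (0.1 equiv), MeOH/CH2Cl2, 0 °C
Reagents that add atoms: none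
Why: Acid-catalysed methanolysis distinguishes the far more labile triethylsilyl ether from the tert-butyldimethylsilyl ether and is done on the robust open chain, before the acid-sensitive ring exists.

**Step 10**
Reactants: 16 (3S,5E,9Z)-9-[(tert-butyldimethylsilyloxy)methyl]-5-methyldodeca-1,5,9,11-tetraen-3-ol
Product: 17 (1S,2Z,4Z,8E)-5-[(tert-butyldimethylsilyloxy)methyl]-9-methylcyclodeca-2,4,8-trien-1-ol (C1=C10 and C4=C5 ring-trans, C6=C7 ring-cis)
Conditions: second-generation Grubbs catalyst (10 mol %), 1,4-benzoquinone (20 mol %), CH2Cl2 (0.5 mM, slow addition, argon sparge), 40 °C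
Reagents that add atoms: none
Why: In this ene–diene ring-closing metathesis the ruthenium alkylidene loads on the monosubstituted alkene of the allylic alcohol and closes on the terminal CH=CH2 of the diene with loss of ethene, the trisubstituted alkenes stay inert, and beside the ring-trans C4=C5 the ring should accept the new C6=C7 only as the cis alkene, as in the 4,6-diene of germacrene C.

**Step 11**
Reactants: 17 (1S,2Z,4Z,8E)-5-[(tert-butyldimethylsilyloxy)methyl]-9-methylcyclodeca-2,4,8-trien-1-ol; 18 2-bromopropanoic acid (racemic)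
Product: 20 (3S,3aR,4S,6E,10Z,11aR)-10-[(tert-butyldimethylsilyloxy)methyl]-4-hydroxy-3,6-dimethyl-3a,4,5,8,9,11a-hexahydrocyclodeca[b]furan-2(3H)-one (15-O-TBS-11β,13-dihydrosalonitenolide), via 11-epi-lactone 19 (not isolated)
Conditions: [Cu(dap)2]Cl (2 mol %; dap = 2,9-bis(4-methoxyphenyl)-1,10-phenanthroline), 18 (1.3 equiv), K2HPO4 (2.5 equiv), MeCN, 530 nm LED, 20 °C; then DBU (3 equiv), 50 °C
Reagents that add atoms: 2-bromopropanoic acid (18), CC(Br)C(=O)O
Why: Green light excites [Cu(dap)2]+ (monovalent copper), which cleaves the C–Br bond of the carboxylate of 18; the electrophilic 1-carboxyethyl radical adds to C7, the allyl radical C6–C5–C4 so formed is taken up by the divalent copper carboxylate/bromide, and C6–O bond formation (directly, as in the Kharasch–Sosnovsky reaction, or through the allylic bromide) returns monovalent copper, so that C7–C11 and O–C6 are made in one catalytic cycle. The closest known reaction types are the radical addition of 2-bromoalkanoic acids to alkenes, which gives 4-alkanolides directly, and the Mn(OAc)3 lactone annulation of 1,3-dienes with carboxylic acids. The one ring closed is the five-membered lactone, by 5-exo attack of the carboxylate oxygen on the C6 end of the allyl unit, whereas attack at C4 would need a seven-membered ring and a fully substituted centre; C4=C5 is thereby restored with the geometry it had in 17, because the allyl unit does not rotate within its lifetime. C7 is controlled by C8: 1,3-allylic strain across the Z C6=C7 bond holds H8 in the diene plane, C9 and the rest of the ring cover one face, and the radical enters on the open face, which carries only the small hydroxyl group that can hydrogen-bond to the incoming carboxyl group, so that 8S should give 7R. C6 is controlled by C7, since the lactone closes through the conformer in which H7 eclipses C5 while C8 and C11 lie on opposite faces of the allyl plane (also the crown shape of an E,E-cyclodeca-1,5-diene), which makes the ring fusion trans (6R), and C11, first formed as a mixture with 19, is equilibrated by DBU through the lactone enolate to the all-trans 11S isomer with C13 anti to C8. The step needs site selectivity for the diene over C1=C10 and for C7 over C4, secured by the allyl stabilisation of the adduct radical, by C7 being the only unsubstituted diene terminus and by a near-stoichiometric charge of 18, while the phosphate buffer protects the acid-sensitive 1,5-diene from transannular cyclisation and the low triplet energy of the copper complex avoids sensitised diene isomerisation.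

**Step 12**
Reactants: 21 ethyl 2-(hydroxymethyl)acrylate
Product: 22 ethyl 2-[(tert-butyldimethylsilyloxy)methyl]acrylate
Conditions: TBSCl, imidazole, CH2Cl2, 0 °C to rt
Reagents that add atoms: tert-butylchlorodimethylsilane, CC(C)(C)[Si](C)(C)Cl
Why: Routine silylation of the primary alcohol prevents self-esterification of the side-chain acid later on.

**Step 13**
Reactants: 22 ethyl 2-[(tert-butyldimethylsilyloxy)methyl]acrylate
Product: 23 2-[(tert-butyldimethylsilyloxy)methyl]acrylic acid
Conditions: LiOH, THF/H2O, 0 °C to rt; then 1 M HCl to pH 4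
Reagents that add atoms: lithium hydroxide, [Li+].[OH-]
Why: Mild saponification of the unhindered ethyl ester and a cautious acidification leave the silyl ether and the acrylate alkene intact.

**Step 14**
Reactants: 20 15-O-TBS-11β,13-dihydrosalonitenolide; 23 2-[(tert-butyldimethylsilyloxy)methyl]acrylic acid
Product: 24 (3S,3aR,4S,6E,10Z,11aR)-10-[(tert-butyldimethylsilyloxy)methyl]-3,6-dimethyl-2-oxo-2,3,3a,4,5,8,9,11a-octahydrocyclodeca[b]furan-4-yl 2-[(tert-butyldimethylsilyloxy)methyl]acrylate
Conditions: N,N'-diisopropylcarbodiimide, DMAP (0.3 equiv), CH2Cl2, 0 °C to rt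
Reagents that add atoms: 2-[(tert-butyldimethylsilyloxy)methyl]acrylic acid (23), C=C(CO[Si](C)(C)C(C)(C)C)C(=O)O
Why: The Steglich esterification acylates the only free hydroxyl (C8–OH) at oxygen, so C8 keeps its configuration and the conditions are too mild to epimerise C11.

**Step 15**
Reactants: 24 bis-silyl ether of the target
Product: 25 (3S,3aR,4S,6E,10Z,11aR)-10-(hydroxymethyl)-3,6-dimethyl-2-oxo-2,3,3a,4,5,8,9,11a-octahydrocyclodeca[b]furan-4-yl 2-(hydroxymethyl)acrylate (11β,13-dihydroonopordopicrin, CNP0167163.3)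
Conditions: Et3N·3HF, MeCN, 0 °C to rt
Reagents that add atoms: none
Why: Nearly neutral fluoride-mediated cleavage of both primary silyl ethers should spare the acrylate, the lactone and the acid-sensitive 1,5-diene and touches no stereocentre.

**Compound list**
1 | (R)-2-vinyloxirane | C=C[C@@H]1CO1 | starting material
2 | lithium acetylide–ethane-1,2-diamine complex | [Li+].[C-]#C.NCCN | starting material
3 | (3S)-hex-1-en-5-yn-3-ol | C=C[C@@H](O)CC#C | intermediate
4 | triethyl{[(3S)-hex-1-en-5-yn-3-yl]oxy}silane | C=C[C@@H](O[Si](CC)(CC)CC)CC#C | intermediate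
5 | oxirane | C1CO1 | starting material
6 | dimethyl[(1E,4S)-2-methyl-4-(triethylsilyloxy)hexa-1,5-dien-1-yl]alane | C=C[C@@H](O[Si](CC)(CC)CC)C/C(C)=C/[Al](C)C | intermediate
7 | lithium butyl(dimethyl)[(1E,4S)-2-methyl-4-(triethylsilyloxy)hexa-1,5-dien-1-yl]alanate | [Li+].C=C[C@@H](O[Si](CC)(CC)CC)C/C(C)=C/[Al-](C)(C)CCCC | intermediate
8 | (3E,6S)-4-methyl-6-(triethylsilyloxy)octa-3,7-dien-1-ol | C=C[C@@H](O[Si](CC)(CC)CC)C/C(C)=C/CCO | intermediate
9 | (3S,5E)-8-iodo-5-methyl-3-(triethylsilyloxy)octa-1,5-diene | C=C[C@@H](O[Si](CC)(CC)CC)C/C(C)=C/CCI | intermediate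
10 | 4-bromofuran-2(5H)-one | O=C1C=C(Br)CO1 | starting material
11 | [(3E,6S)-4-methyl-6-(triethylsilyloxy)octa-3,7-dien-1-yl]zinc iodide | C=C[C@@H](O[Si](CC)(CC)CC)C/C(C)=C/CC[Zn]I | intermediate
12 | 4-[(3E,6S)-4-methyl-6-(triethylsilyloxy)octa-3,7-dien-1-yl]furan-2(5H)-one | C=C[C@@H](O[Si](CC)(CC)CC)C/C(C)=C/CCC1=CC(=O)OC1 | intermediate
13 | 4-[(3E,6S)-4-methyl-6-(triethylsilyloxy)octa-3,7-dien-1-yl]-2,5-dihydrofuran-2-ol | C=C[C@@H](O[Si](CC)(CC)CC)C/C(C)=C/CCC1=CC(O)OC1 | intermediate
14 | (2Z)-2-[(3E,6S)-4-methyl-6-(triethylsilyloxy)octa-3,7-dien-1-yl]penta-2,4-dien-1-ol | C=C[C@@H](O[Si](CC)(CC)CC)C/C(C)=C/CC/C(CO)=C/C=C | intermediate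
15 | (3S,5E,9Z)-9-[(tert-butyldimethylsilyloxy)methyl]-5-methyl-3-(triethylsilyloxy)dodeca-1,5,9,11-tetraene | C=C[C@@H](O[Si](CC)(CC)CC)C/C(C)=C/CC/C(CO[Si](C)(C)C(C)(C)C)=C/C=C | intermediate
16 | (3S,5E,9Z)-9-[(tert-butyldimethylsilyloxy)methyl]-5-methyldodeca-1,5,9,11-tetraen-3-ol | C=C[C@@H](O)C/C(C)=C/CC/C(CO[Si](C)(C)C(C)(C)C)=C/C=C | intermediate
17 | (1S,2Z,4Z,8E)-5-[(tert-butyldimethylsilyloxy)methyl]-9-methylcyclodeca-2,4,8-trien-1-ol | C1/C(C)=C/CC/C(CO[Si](C)(C)C(C)(C)C)=C/C=C\[C@H]1O | intermediate
18 | 2-bromopropanoic acid (racemic) | CC(Br)C(=O)O | starting material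
19 | (3R,3aR,4S,6E,10Z,11aR)-10-[(tert-butyldimethylsilyloxy)methyl]-4-hydroxy-3,6-dimethyl-3a,4,5,8,9,11a-hexahydrocyclodeca[b]furan-2(3H)-one (11-epimer of 20) | O[C@H]1C/C(C)=C/CC/C(CO[Si](C)(C)C(C)(C)C)=C/[C@H]2OC(=O)[C@H](C)[C@H]12 | intermediate
20 | (3S,3aR,4S,6E,10Z,11aR)-10-[(tert-butyldimethylsilyloxy)methyl]-4-hydroxy-3,6-dimethyl-3a,4,5,8,9,11a-hexahydrocyclodeca[b]furan-2(3H)-one | O[C@H]1C/C(C)=C/CC/C(CO[Si](C)(C)C(C)(C)C)=C/[C@H]2OC(=O)[C@@H](C)[C@H]12 | intermediate
21 | ethyl 2-(hydroxymethyl)acrylate | C=C(CO)C(=O)OCC | starting material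
22 | ethyl 2-[(tert-butyldimethylsilyloxy)methyl]acrylate | C=C(CO[Si](C)(C)C(C)(C)C)C(=O)OCC | intermediate
23 | 2-[(tert-butyldimethylsilyloxy)methyl]acrylic acid | C=C(CO[Si](C)(C)C(C)(C)C)C(=O)O | intermediate
24 | bis(tert-butyldimethylsilyl) ether of the target | C=C(CO[Si](C)(C)C(C)(C)C)C(=O)O[C@H]1C/C(C)=C/CC/C(CO[Si](C)(C)C(C)(C)C)=C/[C@H]2OC(=O)[C@@H](C)[C@H]12 | intermediate
25 | 11β,13-dihydroonopordopicrin (CNP0167163.3) | C=C(CO)C(=O)O[C@H]1C/C(C)=C/CC/C(CO)=C/[C@H]2OC(=O)[C@@H](C)[C@H]12 | target

**Step count**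
- Total: 15 steps.
- Longest linear sequence: 13 steps (steps 1–11, 14, 15).

**Steps most likely to fail**

*Step 11 (key step).*
- What may go wrong: face selectivity at C7 may erode, the lactone may close cis-fused, or C1=C10 may capture the allyl intermediate across the ring.
- Fallback: it sets out from 17 and comes back at 20. The radical is generated oxidatively from a C–H acid, and C11 is set in a separate event.
- Methylmalonic acid with Mn(OAc)3·2H2O (trivalent manganese) and Cu(OAc)2 (divalent copper, which oxidises the allyl radical) is used in KOAc-buffered AcOH/MeCN at 25 °C. This known mild carbolactonisation would give the 11-carboxy lactone F1.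
- Heating F1 with DBU in toluene at 90 °C would decarboxylate it through the lactone enol. The same base equilibrates C11, giving 20.

*Step 10.*
- What may go wrong: the reversible metathesis may drain into oligomers because of ring strain, and ruthenium hydrides may isomerise the allylic alcohol.
- Fallback: it sets out from 9 and comes back at 17. The ring is closed instead at C5–C6 by an irreversible, stereoretentive sp2–sp2 coupling.
- Iodine–lithium exchange on 9 (t-BuLi) is followed by transmetalation with MgBr2·OEt2. CuI-catalysed anti-carbomagnesiation of propargyl alcohol (deprotonated beforehand with i-PrMgCl) and iodinolysis would then give the (Z)-iodoalkenol F2, with iodine cis to CH2OH through the magnesium chelate.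
- TBSCl/imidazole would give the silyl ether F3.
- Z-selective cross-metathesis of the monosubstituted alkene with vinylboronic acid pinacol ester would give the (Z)-alkenylboronate F4. The catalyst is Mo(N-2,6-i-Pr2C6H3)(CHCMe2Ph)(2,5-dimethylpyrrolide)(O-2,6-(2,4,6-i-Pr3C6H2)2C6H3).
- An intramolecular Suzuki–Miyaura coupling (PdCl2(dppf), Cs2CO3, DMF/H2O, high dilution) would give the cyclic triethylsilyl ether F5.
- PPTS in MeOH at 0 °C would release 17.

*Step 7.*
- What may go wrong: lactol 13 may dehydrate to the 3-substituted furan, and the open hydroxy enal may isomerise from Z to E before olefination.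
- Fallback: it sets out from 12 and comes back at 15, and it never passes through a lactol.
- Aminolysis of the butenolide with MeNH(OMe)·HCl and i-PrMgCl (THF, −20 °C) would give the (Z)-hydroxy Weinreb amide F6.
- Immediate silylation (TBSCl, imidazole) would give the silyl ether F7.
- i-Bu2AlH at −78 °C would give the (Z)-enal F8.
- Wittig methylenation (Ph3PCH3Br, KN(SiMe3)2) would give 15.

**Further compounds**
F1 | step 11 | (3aR,4S,6E,10Z,11aR)-10-[(tert-butyldimethylsilyloxy)methyl]-4-hydroxy-3,6-dimethyl-2-oxo-2,3,3a,4,5,8,9,11a-octahydrocyclodeca[b]furan-3-carboxylic acid | O[C@H]1C/C(C)=C/CC/C(CO[Si](C)(C)C(C)(C)C)=C/[C@H]2OC(=O)C(C)(C(=O)O)[C@H]12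
F2 | step 10 | (2Z)-3-iodo-2-[(3E,6S)-4-methyl-6-(triethylsilyloxy)octa-3,7-dien-1-yl]prop-2-en-1-ol | C=C[C@@H](O[Si](CC)(CC)CC)C/C(C)=C/CC/C(CO)=C/I
F3 | step 10 | tert-butyldimethylsilyl ether of F2 | C=C[C@@H](O[Si](CC)(CC)CC)C/C(C)=C/CC/C(CO[Si](C)(C)C(C)(C)C)=C/I
F4 | step 10 | (Z)-alkenylboronic acid pinacol ester derived from F3 | CC1(C)OB(OC1(C)C)/C=C\[C@@H](O[Si](CC)(CC)CC)C/C(C)=C/CC/C(CO[Si](C)(C)C(C)(C)C)=C/I
F5 | step 10 | triethylsilyl ether of 17 | C1/C(C)=C/CC/C(CO[Si](C)(C)C(C)(C)C)=C/C=C\[C@H]1O[Si](CC)(CC)CC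
F6 | step 7 | (2Z,6E,9S)-3-(hydroxymethyl)-N-methoxy-N,7-dimethyl-9-(triethylsilyloxy)undeca-2,6,10-trienamide | C=C[C@@H](O[Si](CC)(CC)CC)C/C(C)=C/CC/C(CO)=C/C(=O)N(C)OC
F7 | step 7 | tert-butyldimethylsilyl ether of F6 | C=C[C@@H](O[Si](CC)(CC)CC)C/C(C)=C/CC/C(CO[Si](C)(C)C(C)(C)C)=C/C(=O)N(C)OC
F8 | step 7 | (2Z,6E,9S)-3-[(tert-butyldimethylsilyloxy)methyl]-7-methyl-9-(triethylsilyloxy)undeca-2,6,10-trienal | C=C[C@@H](O[Si](CC)(CC)CC)C/C(C)=C/CC/C(CO[Si](C)(C)C(C)(C)C)=C/C=O
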